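# Dodoviscin G by closure of ring C at carbon: synthesis design

Numbers 1–28 refer to the compound list after the steps. Compound 24 is the key-step precursor, 26 its product and 28 the target.

## The problem

Dodoviscin G (28) is a 3,6-dimethoxy-5,7,4'-trihydroxyflavone. Its ring B carries a prenyl group on one side of the 4'-hydroxyl and an (E)-4-hydroxy-3-methylbut-2-enyl group on the other. There is no stereocentre. The only stereochemical element is the E trisubstituted alkene of the oxidised chain, which nothing else in the molecule can control, so it must be made by a reaction that is selective in its own right and then left alone. The two C5 chains differ by one oxygen, so they have to be attached to ring B one after the other. Ring A is oxygenated at C5, C6 and C7 and carries O1 at C8a, so closing ring C onto an unsymmetrical ring A precursor raises the 6-methoxy versus 8-methoxy question. The late intermediates are fragile: a prenyl group next to a free phenol cyclises to a chroman in strong acid, the primary allylic alcohol can ionise, and three alkenes rule out hydrogenolysis and electrophilic oxidants. One feature simplifies the problem. The phenol that supplies O1 and ring A (a 4-methoxyphenol oxygenated at C3 and C5) has a mirror plane through the carbons that become C8a and C6, so acylation at either ortho carbon forms the same C4–C4a bond and only the 6-methoxy isomer. Each of those carbons is ortho and para to an oxygen substituent, which allows a mild acylating agent to close ring C.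

## Retrosynthesis

**Protecting groups (28 ⇒ 27 ⇒ 26).** The cuts are the O–acyl bond of an allylic pivalate and three O–CH2 bonds of methoxymethyl ethers on the phenols. Benzyl ethers were rejected: their removal needs a boron halide or hydrogen, and neither reliably spares a prenyl group next to a phenol or an allylic ester. Silyl ethers on the phenols would not survive the basic steps. The acetals come off with dilute acid in methanol, the usual finish for prenylated flavonoids. During that step the pivalate keeps the allylic oxygen from ionising, and methoxide then frees the alcohol. The forward steps must leave the alkenes and the pyranone untouched.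

**Ring C (26 ⇒ 24, C4–C4a).** Flavone 26 is cut between the carbonyl carbon and ring A, which leads back to the 3-aryloxy-2-methoxyacrylic acid 24, activated in the flask as the mixed trifluoroacetic anhydride 25. The neighbouring cuts are O1–C2 (cyclodehydration of a diketone) and O1–C8a. Both need a ring A ketone with differentiated ortho positions, which means five different substituents on one benzene ring. The C4–C4a cut needs only a symmetric phenol. In 24 the two aryl rings are joined through a single enol ether and all oxygen functions are in place. The forward reaction must be a Friedel–Crafts acylation mild enough for acetals and trisubstituted alkenes.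

**Enol ether and acid (24 ⇒ 23 ⇒ 22 + 4).** The acid is stored as the 2-(trimethylsilyl)ethyl ester 23. Hydroxide would attack the pivalate before this hindered, deactivated acrylate ester, whereas fluoride removes the silylethyl group and touches nothing else. The O1–C2 bond is cut next, giving phenol 4 and enol tosylate 22. The alternative, adding the phenol to an aryl propiolate, would give an acrylate without the C3 oxygen and force a late oxidation in the presence of three alkenes. The forward reaction is an addition–elimination at a fully substituted acrylate.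

**C2–C3 (22 ⇒ 21 ⇒ 19 + 7).** Tosylate 22 comes from β-keto ester 21. Cutting C2–C3 of 21 gives benzoate 19 and the lithium enolate 20 of 2-(trimethylsilyl)ethyl methoxyacetate 7. This crossed Claisen condensation uses the benzoate as it stands and brings in C3, C4 and the 3-methoxy group in one piece. An aldol–oxidation sequence would need an aldehyde oxidation level on ring B, which clashes with the chain chemistry.

**Ring A fragment (4 ⇒ 2 ⇒ 1).** The C–O bond para to the methoxy group of 4 is cut, leading through boronate 3 to the bis(methoxymethyl) ether 2 of 2-methoxyresorcinol 1. Electrophilic substitution of 2 would go ortho to the acetal oxygens. Sterically governed C–H borylation goes to the one C–H with no ortho neighbour. Acetal protecting groups also carry no aryl C–H that could be borylated, which benzyl groups would.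

**Prenyl group (19 ⇒ 18 ⇒ 15 + 17).** After removal of the pivalate, the aryl–CH2 bond of the prenyl group is cut, giving aryl bromide 15 and prenylzinc bromide 17, made from prenyl bromide 16. A linear-selective Negishi coupling is preferred to C-alkylation of a phenoxide, which would give O- and C-alkylation mixtures. It is placed before the acylation so that no allylic ester meets the palladium catalyst.

**E-alkene (15 ⇒ 14 ⇒ 12 + 13).** The allylic alcohol goes back to enal 14, and the C=C bond of 14 is cut into allylarene 12 and methacrolein 13. Cross-metathesis with a 2-substituted acrolein is the standard E-selective route to this chain. It is run while the molecule has only one alkene, so the later prenyl group cannot compete for the catalyst.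

**Allyl group (12 ⇒ 11 ⇒ 10 ⇒ 8 + 9).** The aryl–allyl bond is cut by a Claisen rearrangement of allyl ether 10, made from methyl 3-bromo-4-hydroxybenzoate 8 and allyl bromide 9. The bromine of 8 blocks one ortho position and is kept for the prenyl coupling, so the two chains are differentiated from the first step.

**Ester reagent (7 ⇒ 5 + 6).** Ester 7 is cut at its acyl–oxygen bond into methoxyacetyl chloride 5 and 2-(trimethylsilyl)ethanol 6.

## Roads not taken

**Alternative 1: three-component carbonylative annulation.** The cut removes C4a–C4, C4–C3 and O1–C2 together. In the forward step the ortho-iodophenol A2 (one iodination away from phenol 4), carbon monoxide A4 and the ring B arylacetylene A3 combine under PdCl2(PPh3)2 in diethylamine. An acylpalladium species captures the alkyne, and the phenoxide closes 6-endo on the resulting alkynone to give flavone A1.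
- Merits: three bonds in one step, no acid, and the same symmetric ring A logic.
- Weak points: A1 has no oxygen at C3, so hydroxylation and methylation must follow (two to three steps), and the usual epoxidising oxidants would attack the three electron-rich alkenes. The iodide of A2 is flanked by two oxygen substituents, which slows oxidative addition. 5-exo closure to an aurone is a known competitor. A3 needs a homologation that benzoate 19 does not.
- Comparison: this road is better in convergence and in the mildness of ring formation. The chosen plan offsets this by bringing the 3-methoxy group in with ester 7, so no oxidation is needed late.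

**Alternative 2: ring A grown on a pyranone.** The cut removes C8–C7 and C6–C5. In the forward step the 2-methyl group of pyranone ester A5 is deprotonated to a dienolate and acylated by methyl methoxyacetate A6. The new ketone enolate then closes on the ring ester and aromatises to A7.
- Merits: the ring A pattern is fixed by construction, the 5- and 7-hydroxyls appear free, and no electrophilic aromatic substitution is needed.
- Weak points: A5 is a fully substituted 4-pyranone that itself needs a multi-step synthesis with the sensitive ring B attached. Acylating a dienolate with an enolisable α-alkoxy ester competes with proton transfer and O-acylation. Strong base can open the pyranone.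
- Comparison: this road is better in needing no protecting groups on ring A. The chosen plan offsets this with a two-step ring A fragment and established precedent for each bond-forming reaction.

**Alternative 3: Ullmann closure at O1–C8a.** The cut removes the aryl–oxygen bond. In the forward step the enolate oxygen of the 2-methoxy-1,3-diketone A8 displaces the ortho bromide under CuI catalysis to give the fully protected flavone A9.
- Merits: base-only conditions, the 3-methoxy group is present, and C-arylation is geometrically impossible.
- Weak points: the bromine of A8 sits ortho to the acyl group and meta to two oxygens, the position electrophilic bromination avoids, so the ring A ketone needs a longer, regiochemically delicate synthesis. The diketone must be made from a ketone with two ortho substituents.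
- Comparison: this road is better in functional-group tolerance at the ring-closing step and would allow a silyl ether on the chain. The chosen plan needs a buffered acylation and one extra ester step, and offsets these with the symmetry of phenol 4, which makes the ring A fragment short and the regiochemistry certain.

Key step: step 15

Remark (assumption on the chemistry): enol tosylate 22 and acrylates 23–25 are drawn as the E isomers expected from chelate-controlled tosylation and substitution with retention; a Z isomer, if formed, is carried along because step 15 can equilibrate the alkene. ArB stands for 4-(methoxymethoxy)-3-(3-methylbut-2-en-1-yl)-5-[(E)-3-methyl-4-(pivaloyloxy)but-2-en-1-yl]phenyl and ArA for 4-methoxy-3,5-bis(methoxymethoxy)phenyl.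

## Route

Step 1
Reactants: 1 2-methoxyresorcinol
Product: 2 2-methoxy-1,3-bis(methoxymethoxy)benzene
Conditions: MOMCl (2.5 equiv), iPr2NEt, CH2Cl2, 0 °C to rt
Reagents that add atoms: chloromethyl methyl ether, COCCl
Why: Twofold O-alkylation of the phenols by an α-chloro ether (methoxymethyl ether formation); there is no competing site.

Step 2
Reactants: 2 2-methoxy-1,3-bis(methoxymethoxy)benzene
Product: 4 4-methoxy-3,5-bis(methoxymethoxy)phenol, via aryl pinacol boronate 3 (not isolated)
Conditions: [Ir(OMe)(cod)]2 (1.5 mol %), 4,4'-di-tert-butyl-2,2'-bipyridine (3 mol %), B2pin2 (1.0 equiv), THF, 80 °C; then aq NaOH, 30% H2O2, 0 °C to rt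
Reagents that add atoms: bis(pinacolato)diboron, CC1(C)OB(OC1(C)C)B1OC(C)(C)C(C)(C)O1 (boron of 3 only); hydrogen peroxide, OO (phenol oxygen of 4)
Why: Iridium-catalysed C–H borylation is governed by sterics, and C5 of 2 is the only ring C–H without an ortho substituent. Alkaline peroxide then converts the boronate into the phenol by aryl migration from boron to oxygen, without exposing the acetals to acid (one-pot borylation–oxidation).

Step 3
Reactants: 5 methoxyacetyl chloride; 6 2-(trimethylsilyl)ethanol
Product: 7 2-(trimethylsilyl)ethyl methoxyacetate
Conditions: Et3N, DMAP (cat.), CH2Cl2, 0 °C to rt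
Reagents that add atoms: none
Why: Acylation of a primary alcohol by an acid chloride (nucleophilic acyl substitution).

Step 4
Reactants: 8 methyl 3-bromo-4-hydroxybenzoate; 9 allyl bromide
Product: 10 methyl 4-(allyloxy)-3-bromobenzoate
Conditions: K2CO3, acetone, reflux
Reagents that add atoms: none
Why: Williamson ether synthesis on an acidic phenol; O-alkylation is the normal outcome in a polar solvent with carbonate.

Step 5
Reactants: 10 methyl 4-(allyloxy)-3-bromobenzoate
Product: 11 methyl 3-allyl-5-bromo-4-hydroxybenzoate
Conditions: N,N-diethylaniline, 190 °C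
Reagents that add atoms: none
Why: Aromatic Claisen rearrangement ([3,3] shift, then tautomerisation). Bromine blocks one ortho position and the ester the para position, so the allyl group can only go to the free ortho carbon.

Step 6
Reactants: 11 methyl 3-allyl-5-bromo-4-hydroxybenzoate
Product: 12 methyl 3-allyl-5-bromo-4-(methoxymethoxy)benzoate
Conditions: MOMCl, iPr2NEt, CH2Cl2, 0 to 40 °C
Reagents that add atoms: chloromethyl methyl ether, COCCl
Why: Methoxymethyl ether formation on the phenol; the acetal is inert to the ruthenium, hydride, organozinc and enolate chemistry that follows.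

Step 7
Reactants: 12 methyl 3-allyl-5-bromo-4-(methoxymethoxy)benzoate; 13 methacrolein
Product: 14 methyl 3-bromo-4-(methoxymethoxy)-5-[(E)-3-methyl-4-oxobut-2-en-1-yl]benzoate
Conditions: 13 (10 equiv), second-generation Hoveyda–Grubbs catalyst RuCl2(H2IMes)(=CH-C6H4-2-OiPr) (5 mol %), CH2Cl2, 40 °C
Reagents that add atoms: none
Why: Olefin cross-metathesis of a terminal alkene with a 2-substituted acrolein. The trisubstituted enal forms under thermodynamic control with the formyl group trans to the benzylic CH2, which sets the only stereogenic alkene of the target as E. At this stage no other alkene can engage the catalyst.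

Step 8
Reactants: 14 methyl 3-bromo-4-(methoxymethoxy)-5-[(E)-3-methyl-4-oxobut-2-en-1-yl]benzoate
Product: 15 methyl 3-bromo-5-[(E)-4-hydroxy-3-methylbut-2-en-1-yl]-4-(methoxymethoxy)benzoate
Conditions: NaBH4, CeCl3·7H2O, MeOH, 0 °C
Reagents that add atoms: none
Why: Luche reduction gives clean 1,2-reduction of the enal; the benzoate and the alkene geometry are untouched.

Step 9
Reactants: 15 methyl 3-bromo-5-[(E)-4-hydroxy-3-methylbut-2-en-1-yl]-4-(methoxymethoxy)benzoate; 16 prenyl bromide
Product: 18 methyl 3-[(E)-4-hydroxy-3-methylbut-2-en-1-yl]-4-(methoxymethoxy)-5-(3-methylbut-2-en-1-yl)benzoate, via prenylzinc bromide 17 (not isolated)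
Conditions: 16, Zn dust, LiCl, THF, rt (gives 17, 2.5 equiv); then 15, Pd(OAc)2 (2 mol %), CPhos (4 mol %), THF, rt
Reagents that add atoms: zinc, [Zn] (in 17 only)
Why: Negishi coupling of an allylic zinc halide; with a bulky biarylphosphine, reductive elimination takes place at the unsubstituted allyl terminus and gives the linear prenyl arene. The first equivalent of 17 is consumed by the hydroxyl group, and the resulting zinc alkoxide, unlike an allylic ester, cannot be ionised by zerovalent palladium, which is why the coupling precedes acylation.

Step 10
Reactants: 18 methyl 3-[(E)-4-hydroxy-3-methylbut-2-en-1-yl]-4-(methoxymethoxy)-5-(3-methylbut-2-en-1-yl)benzoate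
Product: 19 methyl 4-(methoxymethoxy)-3-(3-methylbut-2-en-1-yl)-5-[(E)-3-methyl-4-(pivaloyloxy)but-2-en-1-yl]benzoate
Conditions: PivCl, pyridine, DMAP (cat.), CH2Cl2, 0 °C to rt
Reagents that add atoms: pivaloyl chloride, CC(C)(C)C(Cl)=O
Why: Acylation of the primary allylic alcohol; the hindered ester withstands enolates, carbonate, fluoride and dilute acid in the steps ahead.

Step 11
Reactants: 7 2-(trimethylsilyl)ethyl methoxyacetate; 19 methyl 4-(methoxymethoxy)-3-(3-methylbut-2-en-1-yl)-5-[(E)-3-methyl-4-(pivaloyloxy)but-2-en-1-yl]benzoate
Product: 21 2-(trimethylsilyl)ethyl 3-ArB-2-methoxy-3-oxopropanoate (racemic at C2), via lithium ester enolate 20 (not isolated)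
Conditions: 7 (2.5 equiv), LiN(iPr)2 (2.6 equiv), THF, −78 °C; then 19, −78 to −20 °C; aq NH4Cl
Reagents that add atoms: lithium diisopropylamide, [Li]N(C(C)C)C(C)C (lithium of 20 only)
Why: Crossed Claisen condensation: the preformed enolate 20 adds to the non-enolisable methyl benzoate, and deprotonation of the β-keto ester by a second equivalent of enolate drives the reaction. The pivalate is too hindered to compete at low temperature. The C2 stereocentre of 21 is labile and is erased in the next step.

Step 12
Reactants: 21 2-(trimethylsilyl)ethyl 3-ArB-2-methoxy-3-oxopropanoate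
Product: 22 2-(trimethylsilyl)ethyl (E)-3-ArB-2-methoxy-3-(tosyloxy)acrylate
Conditions: TsCl, TMEDA, LiCl, MeCN, 0 °C
Reagents that add atoms: p-toluenesulfonyl chloride, Cc1ccc(cc1)S(Cl)(=O)=O
Why: Enol tosylation of a β-keto ester by soft enolisation; the lithium chelate between the two carbonyl oxygens is sulfonylated at the ketone oxygen, which places the tosyloxy group cis to the ester (the E descriptor for this substitution pattern).

Step 13
Reactants: 22 2-(trimethylsilyl)ethyl (E)-3-ArB-2-methoxy-3-(tosyloxy)acrylate; 4 4-methoxy-3,5-bis(methoxymethoxy)phenol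
Product: 23 2-(trimethylsilyl)ethyl (E)-3-ArB-3-(ArA-oxy)-2-methoxyacrylate
Conditions: 4 (1.2 equiv), Cs2CO3, DMF, 60 °C
Reagents that add atoms: none
Why: Nucleophilic vinylic substitution by addition–elimination: the unhindered, electron-rich phenoxide adds to the β-carbon of the β-sulfonyloxy acrylate and the ester-stabilised carbanion expels tosylate, forming O1–C2. Retention should give the E isomer, in which the ester is cis to the aryloxy group.

Step 14
Reactants: 23 2-(trimethylsilyl)ethyl (E)-3-ArB-3-(ArA-oxy)-2-methoxyacrylate
Product: 24 (E)-3-ArB-3-(ArA-oxy)-2-methoxyacrylic acid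
Conditions: Bu4NF, THF, 0 °C to rt; cold 0.5 M aq HCl wash
Reagents that add atoms: none
Why: Fluoride attacks silicon and the 2-silylethyl ester fragments by β-elimination to the carboxylate; the pivalate and the acetals are untouched, which a hydroxide saponification of this hindered ester could not guarantee.

Step 15
Reactants: 24 (E)-3-ArB-3-(ArA-oxy)-2-methoxyacrylic acid
Product: 26 2-ArB-3,6-dimethoxy-5,7-bis(methoxymethoxy)-4H-chromen-4-one, via mixed trifluoroacetic anhydride 25 (not isolated)
Conditions: (CF3CO)2O (1.3 equiv), 2,6-di-tert-butyl-4-methylpyridine (3 equiv), CH2Cl2, 0 °C to rt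
Reagents that add atoms: trifluoroacetic anhydride, O=C(OC(=O)C(F)(F)F)C(F)(F)F (trifluoroacetyl group of 25 only)
Why: Trifluoroacetic anhydride turns the acid into mixed anhydride 25, and the hindered pyridine takes up the trifluoroacetic acid so that acetals and alkenes never meet free acid. The acyl carbon of 25, as such or after ionisation to a donor-stabilised acylium ion, is attacked by the ring A carbon ortho to the ether oxygen, and loss of a proton from the arenium ion gives the C4–C4a bond of flavone 26. The closest known reaction is the intramolecular Friedel–Crafts acylation of 3-aryloxyacrylic and 3-aryloxycinnamic acids to chromones and flavones. Ring C closes in a six-membered mode (6-exo attack of the arene carbon on the activated acyl group), and no stereocentre is formed. Site selectivity needs no control, because the two ortho carbons of the aryloxy ring are related by its mirror plane and both give the 6-methoxy isomer; each is ortho and para to an acetal oxygen and about as nucleophilic as a phloroglucinol ether carbon. The acid must be cis to the aryloxy group, as drawn for 24; a Z isomer can rotate about C2–C3 in the acylium ion, whose oxocarbenium resonance form has a single bond there. Five-membered closure onto ring B is disfavoured because its ortho carbons are only meta to the ring B oxygen. Partial loss of an acetal here would do no harm, since the next step removes all three.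

Step 16
Reactants: 26 2-ArB-3,6-dimethoxy-5,7-bis(methoxymethoxy)-4H-chromen-4-one
Product: 27 5,7-dihydroxy-2-{4-hydroxy-3-(3-methylbut-2-en-1-yl)-5-[(E)-3-methyl-4-(pivaloyloxy)but-2-en-1-yl]phenyl}-3,6-dimethoxy-4H-chromen-4-one
Conditions: 3 M aq HCl, MeOH/THF, 40 °C
Reagents that add atoms: none
Why: Acid-catalysed acetal exchange with methanol removes the three methoxymethyl groups under the dilute conditions routinely used for prenylated flavonoids. The pivalate keeps the allylic C–O bond from ionising, and the methyl ethers are inert.

Step 17
Reactants: 27 5,7-dihydroxy-2-{4-hydroxy-3-(3-methylbut-2-en-1-yl)-5-[(E)-3-methyl-4-(pivaloyloxy)but-2-en-1-yl]phenyl}-3,6-dimethoxy-4H-chromen-4-one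
Product: 28 dodoviscin G
Conditions: NaOMe, MeOH, rt to 40 °C, argon; then aq NH4Cl
Reagents that add atoms: none
Why: Methoxide transesterification (Zemplén-type) of the primary allylic pivalate; the flavone is present as its phenoxides, which shields the pyranone from nucleophilic attack, and the E alkene is not touched.

## Compound list

1 | 2-methoxyresorcinol (2-methoxybenzene-1,3-diol) | COc1c(O)cccc1O | starting material
2 | 2-methoxy-1,3-bis(methoxymethoxy)benzene | COCOc1cccc(OCOC)c1OC | intermediate
3 | 2-[4-methoxy-3,5-bis(methoxymethoxy)phenyl]-4,4,5,5-tetramethyl-1,3,2-dioxaborolane | COCOc1cc(B2OC(C)(C)C(C)(C)O2)cc(OCOC)c1OC | intermediate (not isolated)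
4 | 4-methoxy-3,5-bis(methoxymethoxy)phenol | COCOc1cc(O)cc(OCOC)c1OC | intermediate
5 | methoxyacetyl chloride | COCC(=O)Cl | starting material
6 | 2-(trimethylsilyl)ethanol | C[Si](C)(C)CCO | starting material
7 | 2-(trimethylsilyl)ethyl methoxyacetate | COCC(=O)OCC[Si](C)(C)C | intermediate
8 | methyl 3-bromo-4-hydroxybenzoate | COC(=O)c1ccc(O)c(Br)c1 | starting material
9 | allyl bromide | C=CCBr | starting material
10 | methyl 4-(allyloxy)-3-bromobenzoate | COC(=O)c1ccc(OCC=C)c(Br)c1 | intermediate
11 | methyl 3-allyl-5-bromo-4-hydroxybenzoate | COC(=O)c1cc(Br)c(O)c(CC=C)c1 | intermediate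
12 | methyl 3-allyl-5-bromo-4-(methoxymethoxy)benzoate | COCOc1c(Br)cc(C(=O)OC)cc1CC=C | intermediate
13 | methacrolein | CC(=C)C=O | starting material
14 | methyl 3-bromo-4-(methoxymethoxy)-5-[(E)-3-methyl-4-oxobut-2-en-1-yl]benzoate | COCOc1c(Br)cc(C(=O)OC)cc1C/C=C(\C)C=O | intermediate
15 | methyl 3-bromo-5-[(E)-4-hydroxy-3-methylbut-2-en-1-yl]-4-(methoxymethoxy)benzoate | COCOc1c(Br)cc(C(=O)OC)cc1C/C=C(\C)CO | intermediate
16 | prenyl bromide (1-bromo-3-methylbut-2-ene) | CC(C)=CCBr | starting material
17 | prenylzinc bromide | CC(C)=CC[Zn]Br | intermediate (not isolated)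
18 | methyl 3-[(E)-4-hydroxy-3-methylbut-2-en-1-yl]-4-(methoxymethoxy)-5-(3-methylbut-2-en-1-yl)benzoate | COCOc1c(CC=C(C)C)cc(C(=O)OC)cc1C/C=C(\C)CO | intermediate
19 | methyl 4-(methoxymethoxy)-3-(3-methylbut-2-en-1-yl)-5-[(E)-3-methyl-4-(pivaloyloxy)but-2-en-1-yl]benzoate | COCOc1c(CC=C(C)C)cc(C(=O)OC)cc1C/C=C(\C)COC(=O)C(C)(C)C | intermediate
20 | lithium enolate of 7 (chelated geometry drawn; it plays no role in the outcome) | CO/C=C(\O[Li])OCC[Si](C)(C)C | intermediate (not isolated)
21 | 2-(trimethylsilyl)ethyl 3-ArB-2-methoxy-3-oxopropanoate (racemic) | COCOc1c(CC=C(C)C)cc(C(=O)C(OC)C(=O)OCC[Si](C)(C)C)cc1C/C=C(\C)COC(=O)C(C)(C)C | intermediate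
22 | 2-(trimethylsilyl)ethyl (E)-3-ArB-2-methoxy-3-(tosyloxy)acrylate | C[Si](C)(C)CCOC(=O)/C(OC)=C(\OS(=O)(=O)c1ccc(C)cc1)c1cc(CC=C(C)C)c(OCOC)c(C/C=C(\C)COC(=O)C(C)(C)C)c1 | intermediate
23 | 2-(trimethylsilyl)ethyl (E)-3-ArB-3-[4-methoxy-3,5-bis(methoxymethoxy)phenoxy]-2-methoxyacrylate | C[Si](C)(C)CCOC(=O)/C(OC)=C(\Oc1cc(OCOC)c(OC)c(OCOC)c1)c1cc(CC=C(C)C)c(OCOC)c(C/C=C(\C)COC(=O)C(C)(C)C)c1 | intermediate
24 | (E)-3-ArB-3-[4-methoxy-3,5-bis(methoxymethoxy)phenoxy]-2-methoxyacrylic acid | OC(=O)/C(OC)=C(\Oc1cc(OCOC)c(OC)c(OCOC)c1)c1cc(CC=C(C)C)c(OCOC)c(C/C=C(\C)COC(=O)C(C)(C)C)c1 | intermediate (key-step precursor)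
25 | mixed anhydride of 24 with trifluoroacetic acid | O=C(OC(=O)C(F)(F)F)/C(OC)=C(\Oc1cc(OCOC)c(OC)c(OCOC)c1)c1cc(CC=C(C)C)c(OCOC)c(C/C=C(\C)COC(=O)C(C)(C)C)c1 | intermediate (not isolated)
26 | 2-ArB-3,6-dimethoxy-5,7-bis(methoxymethoxy)-4H-chromen-4-one | COc1c(OCOC)cc2oc(-c3cc(CC=C(C)C)c(OCOC)c(C/C=C(\C)COC(=O)C(C)(C)C)c3)c(OC)c(=O)c2c1OCOC | intermediate (key-step product)
27 | 5,7-dihydroxy-2-{4-hydroxy-3-(3-methylbut-2-en-1-yl)-5-[(E)-3-methyl-4-(pivaloyloxy)but-2-en-1-yl]phenyl}-3,6-dimethoxy-4H-chromen-4-one | COc1c(O)cc2oc(-c3cc(CC=C(C)C)c(O)c(C/C=C(\C)COC(=O)C(C)(C)C)c3)c(OC)c(=O)c2c1O | intermediate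
28 | dodoviscin G | COc1c(O)cc2oc(-c3cc(CC=C(C)C)c(O)c(C/C=C(\C)CO)c3)c(OC)c(=O)c2c1O | target

## Step count and risk

Total: 17 steps. Longest linear sequence: 14 steps (8 to 28, steps 4–17).

**Step 15 (key step).** Under buffered conditions the push–pull acyl group may be too weak an electrophile, so that ring closure is slow and intermolecular trifluoroacetylation of ring A competes. If the buffer is insufficient, acetals are lost and the prenyl group can cyclise onto the freed phenol. A Z isomer that does not equilibrate could close onto ring B instead. The fallback closes the same C4–C4a bond from the carbanion side (Parham-type cyclisation). It sets out from phenol 4 and tosylate 22. Iodination of 4 (N-iodosuccinimide, MeCN, 0 °C) should give 2-iodo-4-methoxy-3,5-bis(methoxymethoxy)phenol F1. Its phenoxide is put on 22 as in step 13 to give 2-(trimethylsilyl)ethyl (E)-3-ArB-3-[2-iodo-4-methoxy-3,5-bis(methoxymethoxy)phenoxy]-2-methoxyacrylate F2. Iodine–magnesium exchange (iPrMgCl·LiCl, THF, −40 °C) then lets the arylmagnesium attack the neighbouring ester and expel the silylethoxide. This comes back to the route at flavone 26 without any acid. Only the E isomer of F2 can close.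

**Step 13.** Addition to a fully substituted α-alkoxy acrylate may be slow, and the phenoxide may instead attack sulfur (sulfonyl transfer), which returns keto ester 21. The fallback removes the electrophilic sulfur and changes the mechanism to a copper-catalysed coupling. It sets out from 21: Ph3PBr2 and Et3N in CH2Cl2 should give 2-(trimethylsilyl)ethyl (E)-3-ArB-3-bromo-2-methoxyacrylate F3. Ullmann-type vinylation of phenol 4 (CuI, N,N-dimethylglycine, Cs2CO3, dioxane, 90 °C) comes back at 23.

**Step 11.** Self-condensation of enolate 20 may outrun acylation by the electron-rich benzoate, leaving 19 unchanged. The fallback uses a more reactive acyl donor. It sets out from alcohol 18: LiOH in THF/H2O should give 3-[(E)-4-hydroxy-3-methylbut-2-en-1-yl]-4-(methoxymethoxy)-5-(3-methylbut-2-en-1-yl)benzoic acid F4. PivCl (2.2 equiv) and Et3N acylate both the alcohol and the carboxylate to give the mixed pivalic anhydride of 4-(methoxymethoxy)-3-(3-methylbut-2-en-1-yl)-5-[(E)-3-methyl-4-(pivaloyloxy)but-2-en-1-yl]benzoic acid F5. Added to enolate 20 (2 equiv, −78 °C), F5 should be attacked at the aroyl carbonyl, which comes back at 21.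

**Step 9.** The coupling may give some branched (reverse-prenyl) isomer, or the zinc reagent may be quenched faster than it transmetalates, leading to protodebromination. The fallback builds the prenyl group in two stages. It sets out from bromide 15: Stille coupling with allyltributylstannane (Pd(PPh3)4, toluene, 100 °C) should give methyl 3-allyl-5-[(E)-4-hydroxy-3-methylbut-2-en-1-yl]-4-(methoxymethoxy)benzoate F6. Cross-metathesis with 2-methylbut-2-ene (second-generation Grubbs catalyst RuCl2(H2IMes)(PCy3)(=CHPh), CH2Cl2, 40 °C) comes back at 18.

**Step 7.** Ruthenium hydride species may move the allyl double bond into conjugation with the ring, and self-metathesis or erosion of the E geometry may lower the efficiency. The fallback makes the alkene by carbonyl olefination. It sets out from 12: Lemieux–Johnson cleavage (OsO4 cat., NaIO4, 2,6-lutidine, dioxane/H2O) should give methyl 3-bromo-4-(methoxymethoxy)-5-(2-oxoethyl)benzoate F7. An E-selective Wittig reaction with the stabilised ylide 2-(triphenylphosphoranylidene)propanal (toluene, 80 °C) comes back at enal 14.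

## Further compounds

F1 | step 15 | 2-iodo-4-methoxy-3,5-bis(methoxymethoxy)phenol | COCOc1cc(O)c(I)c(OCOC)c1OC
F2 | step 15 | 2-(trimethylsilyl)ethyl (E)-3-ArB-3-[2-iodo-4-methoxy-3,5-bis(methoxymethoxy)phenoxy]-2-methoxyacrylate | C[Si](C)(C)CCOC(=O)/C(OC)=C(\Oc1cc(OCOC)c(OC)c(OCOC)c1I)c1cc(CC=C(C)C)c(OCOC)c(C/C=C(\C)COC(=O)C(C)(C)C)c1
F3 | step 13 | 2-(trimethylsilyl)ethyl (E)-3-ArB-3-bromo-2-methoxyacrylate | C[Si](C)(C)CCOC(=O)/C(OC)=C(\Br)c1cc(CC=C(C)C)c(OCOC)c(C/C=C(\C)COC(=O)C(C)(C)C)c1
F4 | step 11 | 3-[(E)-4-hydroxy-3-methylbut-2-en-1-yl]-4-(methoxymethoxy)-5-(3-methylbut-2-en-1-yl)benzoic acid | COCOc1c(CC=C(C)C)cc(C(=O)O)cc1C/C=C(\C)CO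
F5 | step 11 | mixed pivalic anhydride of 4-(methoxymethoxy)-3-(3-methylbut-2-en-1-yl)-5-[(E)-3-methyl-4-(pivaloyloxy)but-2-en-1-yl]benzoic acid | COCOc1c(CC=C(C)C)cc(C(=O)OC(=O)C(C)(C)C)cc1C/C=C(\C)COC(=O)C(C)(C)C
F6 | step 9 | methyl 3-allyl-5-[(E)-4-hydroxy-3-methylbut-2-en-1-yl]-4-(methoxymethoxy)benzoate | COCOc1c(CC=C)cc(C(=O)OC)cc1C/C=C(\C)CO
F7 | step 7 | methyl 3-bromo-4-(methoxymethoxy)-5-(2-oxoethyl)benzoate | COCOc1c(Br)cc(C(=O)OC)cc1CC=O
A1 | alternative 1 | 3-unsubstituted flavone, 6-methoxy-5,7-bis(methoxymethoxy)-2-aryl-4H-chromen-4-one with methoxymethyl and tert-butyldimethylsilyl protected ring B | COc1c(OCOC)cc2oc(-c3cc(CC=C(C)C)c(OCOC)c(C/C=C(\C)CO[Si](C)(C)C(C)(C)C)c3)cc(=O)c2c1OCOC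
A2 | alternative 1 | 2-iodo-4-methoxy-3,5-bis(methoxymethoxy)phenol | COCOc1cc(O)c(I)c(OCOC)c1OC
A3 | alternative 1 | 5-ethynyl-2-(methoxymethoxy)-1-(3-methylbut-2-en-1-yl)-3-[(E)-4-(tert-butyldimethylsilyloxy)-3-methylbut-2-en-1-yl]benzene | C#Cc1cc(CC=C(C)C)c(OCOC)c(C/C=C(\C)CO[Si](C)(C)C(C)(C)C)c1
A4 | alternative 1 | carbon monoxide | [C-]#[O+]
A5 | alternative 2 | methyl 6-aryl-5-methoxy-2-methyl-4-oxo-4H-pyran-3-carboxylate with protected ring B | COC(=O)c1c(C)oc(-c2cc(CC=C(C)C)c(OCOC)c(C/C=C(\C)CO[Si](C)(C)C(C)(C)C)c2)c(OC)c1=O
A6 | alternative 2 | methyl methoxyacetate | COCC(=O)OC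
A7 | alternative 2 | 5,7-dihydroxy-3,6-dimethoxyflavone with protected ring B | COc1c(O)cc2oc(-c3cc(CC=C(C)C)c(OCOC)c(C/C=C(\C)CO[Si](C)(C)C(C)(C)C)c3)c(OC)c(=O)c2c1O
A8 | alternative 3 | 1-[6-bromo-3-methoxy-2,4-bis(methoxymethoxy)phenyl]-2-methoxy-3-aryl-propane-1,3-dione with protected ring B | COCOc1cc(Br)c(C(=O)C(OC)C(=O)c2cc(CC=C(C)C)c(OCOC)c(C/C=C(\C)CO[Si](C)(C)C(C)(C)C)c2)c(OCOC)c1OC
A9 | alternative 3 | fully protected dodoviscin G (three methoxymethyl ethers, one tert-butyldimethylsilyl ether) | COc1c(OCOC)cc2oc(-c3cc(CC=C(C)C)c(OCOC)c(C/C=C(\C)CO[Si](C)(C)C(C)(C)C)c3)c(OC)c(=O)c2c1OCOC
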